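**Retrosynthetic overview**

- Feature: the ester carbon on C1 of ring A (the benzoate ring, whose C6 carries the ketone) and the phenol oxygen on C6' of ring B (ortho to the ketone carbon C1', next to C5'–Cl) can be tied into a seven-membered lactone, a dibenzo[b,e]oxepine-6,11-dione. The crowded C6–C(=O) bond is therefore made inside a ring.
- Disconnection 1: target ⇒ lactone ketone. Methoxide opening returns the ring A methyl ester and the C6' phenol; acid removes the MOM ether on ring A.
- Disconnection 2 (key): lactone ketone ⇒ aryl ester of 3-chloro-2,6-dihydroxy-4-methylbenzaldehyde with a 2-iodobenzoic acid. Palladium joins the iodine-bearing carbon to the formyl carbon. The tether sits on the chlorine-flanked oxygen, so no aromatic C–H lies ortho to the ester oxygen.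
- Disconnection 3: ester ⇒ 2-iodo-3-methoxy-5-(methoxymethoxy)benzoic acid (from 2-iodo-3-methoxybenzoic acid by iridium C–H borylation and oxidation at C5) plus the mono-silylated chloro dihydroxy aldehyde (from orcinol by ortho-metalation and formylation, chlorination, silylation of the hydrogen-flanked phenol).
- Ring order: both benzene rings are bought; the only ring formed is the seven-membered lactone in the key step, and the last step opens it again.

Key step: step 11

**Route**

Step 1
Reactants: 1 2-iodo-3-methoxybenzoic acid
Product: 2 methyl 2-iodo-3-methoxybenzoate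
Conditions: MeI, K2CO3, DMF, rt
Reagents that add atoms: iodomethane, CI
Why: O-alkylation of the carboxylate (SN2 esterification) does not depend on access to the hindered carbonyl carbon next to iodine, and the aryl iodide and aryl methyl ether are inert.

Step 2
Reactants: 2 methyl 2-iodo-3-methoxybenzoate
Product: 4 methyl 5-hydroxy-2-iodo-3-methoxybenzoate, via aryl pinacol boronate 3 (not isolated)
Conditions: [Ir(OMe)(cod)]2 (1.5 mol %), 4,4'-di-tert-butyl-2,2'-bipyridine (3 mol %), B2pin2, THF, 65 °C; then 30% H2O2, aq NaOH, 0 °C
Reagents that add atoms: bis(pinacolato)diboron, CC1(C)OB(OC1(C)C)B1OC(C)(C)C(C)(C)O1 (its boron stays only in intermediate 3); hydrogen peroxide, OO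
Why: Iridium-catalysed aromatic C–H borylation (Hartwig–Miyaura type) is governed by sterics and should take C5, the only ring hydrogen without an ortho neighbour (C4 lies next to the methoxy group, C6 next to the ester), the carbon–iodine bond being tolerated by this catalyst, and basic peroxide then oxidises the boronate to the phenol, which fixes hydroxyl para and methoxy ortho to iodine without relying on directing effects in an electrophilic iodination.

Step 3
Reactants: 4 methyl 5-hydroxy-2-iodo-3-methoxybenzoate
Product: 5 methyl 2-iodo-3-methoxy-5-(methoxymethoxy)benzoate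
Conditions: MOMCl, i-Pr2NEt, CH2Cl2, 0 °C to rt
Reagents that add atoms: chloromethyl methyl ether, COCCl
Why: O-alkylation of the phenol with the reactive α-chloro ether gives the acetal ether, which is stable to the base, fluoride and palladium steps ahead and falls to mild acid at the end.

Step 4
Reactants: 5 methyl 2-iodo-3-methoxy-5-(methoxymethoxy)benzoate
Product: 6 2-iodo-3-methoxy-5-(methoxymethoxy)benzoic acid
Conditions: LiOH, THF/MeOH/H2O, 40 °C; then cold dilute HCl to pH 3–4
Reagents that add atoms: lithium hydroxide, [Li+].[OH-]
Why: Saponification of the methyl ester; the acetal ether is stable to base and should survive the brief cold acidification.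

Step 5
Reactants: 7 orcinol (5-methylbenzene-1,3-diol)
Product: 8 1,3-bis(methoxymethoxy)-5-methylbenzene
Conditions: MOMCl (2.5 equiv), i-Pr2NEt, CH2Cl2, 0 °C to rt
Reagents that add atoms: chloromethyl methyl ether, COCCl
Why: Double O-alkylation gives the bis-acetal ether, whose two oxygens are strong directing groups for the ortho-metalation that follows.

Step 6
Reactants: 8 1,3-bis(methoxymethoxy)-5-methylbenzene
Product: 11 2,6-dihydroxy-4-methylbenzaldehyde (atranol), via aryllithium 9 (not isolated), via bis-MOM aldehyde 10 (not isolated)
Conditions: n-BuLi, TMEDA, THF, 0 °C; DMF, 0 °C to rt; then 3 M aq HCl, MeOH, 50 °C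
Reagents that add atoms: n-butyllithium, [Li]CCCC (its lithium stays only in intermediate 9); N,N-dimethylformamide, CN(C)C=O
Why: Directed ortho-metalation takes the hydrogen between the two acetal oxygens, the aryllithium is formylated by DMF, and the acidic methanol of the work-up removes both acetal ethers by acetal exchange, which places the formyl group between the two phenols, a position that electrophilic formylation of orcinol does not reach cleanly.

Step 7
Reactants: 11 2,6-dihydroxy-4-methylbenzaldehyde
Product: 12 3-chloro-2,6-dihydroxy-4-methylbenzaldehyde (chloroatranol)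
Conditions: NCS (1.0 equiv), MeCN, 0 °C to rt
Reagents that add atoms: N-chlorosuccinimide, O=C1CCC(=O)N1Cl
Why: Electrophilic aromatic chlorination: the two open positions of 11 are equivalent by symmetry, each ortho to one hydroxyl and para to the other, so one equivalent of NCS should give a single monochloride.

Step 8
Reactants: 12 3-chloro-2,6-dihydroxy-4-methylbenzaldehyde
Product: 13 3-chloro-2-hydroxy-4-methyl-6-{[tri(propan-2-yl)silyl]oxy}benzaldehyde
Conditions: TIPSCl (1.05 equiv), imidazole, DMF, 0 °C
Reagents that add atoms: chlorotri(propan-2-yl)silane, CC(C)[Si](Cl)(C(C)C)C(C)C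
Why: Silylation with the bulky silyl chloride should take the phenol flanked by hydrogen and leave the one wedged between chlorine and the formyl group, and the remaining phenol is then held in a hydrogen bond to the aldehyde, which holds back a second silylation.

Step 9
Reactants: 6 2-iodo-3-methoxy-5-(methoxymethoxy)benzoic acid; 13 3-chloro-2-hydroxy-4-methyl-6-{[tri(propan-2-yl)silyl]oxy}benzaldehyde
Product: 15 6-chloro-2-formyl-5-methyl-3-{[tri(propan-2-yl)silyl]oxy}phenyl 2-iodo-3-methoxy-5-(methoxymethoxy)benzoate, via acid chloride 14 (not isolated)
Conditions: 1-chloro-N,N,2-trimethylprop-1-en-1-amine, CH2Cl2, 0 °C to rt; then 13, Et3N, DMAP (cat.), 0 °C to rt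
Reagents that add atoms: 1-chloro-N,N,2-trimethylprop-1-en-1-amine, CC(C)=C(Cl)N(C)C (its chlorine stays only in intermediate 14)
Why: The α-chloroenamine (Ghosez reagent) makes the acid chloride under neutral conditions that spare the acetal ether, and DMAP-catalysed O-acylation of the single free phenol of 13 fixes the tether on the chlorine-flanked oxygen.

Step 10
Reactants: 15 6-chloro-2-formyl-5-methyl-3-{[tri(propan-2-yl)silyl]oxy}phenyl 2-iodo-3-methoxy-5-(methoxymethoxy)benzoate
Product: 16 6-chloro-2-formyl-3-hydroxy-5-methylphenyl 2-iodo-3-methoxy-5-(methoxymethoxy)benzoate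
Conditions: TBAF, AcOH, THF, 0 °C
Reagents that add atoms: none
Why: Fluoride cleaves the aryl silyl ether (strong Si–F bond, phenoxide leaving group), and the acetic acid buffer protonates the freed phenoxide so that it does not attack the activated aryl ester.

Step 11
Reactants: 16 6-chloro-2-formyl-3-hydroxy-5-methylphenyl 2-iodo-3-methoxy-5-(methoxymethoxy)benzoate
Product: 17 4-chloro-1-hydroxy-10-methoxy-8-(methoxymethoxy)-3-methyldibenzo[b,e]oxepine-6,11-dione
Conditions: PdCl2 (10 mol %), LiCl (0.4 equiv), Na2CO3 (2 equiv), 4 Å MS, DMF (0.01 M), 100 °C, N2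
Reagents that add atoms: none
Why: Proposed new method: PdCl2 (divalent palladium) is reduced in the flask to zerovalent palladium, which inserts into the carbon–iodine bond of ring A; the sodium phenoxide of ring B, ortho to the formyl group, then takes the place of halide on the arylpalladium and holds the formyl C–H at the metal, C–H cleavage gives an aryl(acyl)palladium species, and C–C reductive elimination forms the ring A C6–C(=O) bond. The closest known reaction type is the intermolecular PdCl2/LiCl/Na2CO3 coupling of salicylaldehydes with aryl iodides to 2-hydroxybenzophenones; the tethered version that forms a seven-membered ring is the untested element. The seven-membered lactone ketone ring closes by reductive elimination from an eight-membered palladacycle, formally a 7-exo-trig attack of the aryl carbon on the formyl carbon, and this requires the aryl ester to turn into its s-cis form. No stereocentre is formed. The step needs chemoselectivity for the formyl C–H over an aromatic C–H and over loss of the ester: in 16 chlorine occupies the only ring position ortho to the ester oxygen, so the competing six-ring direct arylation to a benzo[c]chromenone has no C–H to use, the free phenoxide is the only directing group, and high dilution with dry carbonate should hold back intermolecular coupling and acyl transfer.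

Step 12
Reactants: 17 4-chloro-1-hydroxy-10-methoxy-8-(methoxymethoxy)-3-methyldibenzo[b,e]oxepine-6,11-dione
Product: 19 monochlorosulochrin, methyl 2-(3-chloro-2,6-dihydroxy-4-methylbenzoyl)-5-hydroxy-3-methoxybenzoate, via MOM-protected benzophenone ester 18 (not isolated)
Conditions: NaOMe (3 equiv), MeOH/THF, 0 °C to rt; then HCl in MeOH (to about 1 M), 40 °C
Reagents that add atoms: sodium methoxide, [Na+].[O-]C
Why: Methoxide opens the aryl lactone by transesterification with the ring B phenoxide as leaving group, which gives exactly the methyl ester on ring A and the second free phenol on ring B, and acidification in methanol then removes the acetal ether by acetal exchange without touching the methyl ester.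

**Compound list**

1 | 2-iodo-3-methoxybenzoic acid | OC(=O)c1cccc(OC)c1I | starting material
2 | methyl 2-iodo-3-methoxybenzoate | COC(=O)c1cccc(OC)c1I | intermediate
3 | methyl 2-iodo-3-methoxy-5-(4,4,5,5-tetramethyl-1,3,2-dioxaborolan-2-yl)benzoate | COC(=O)c1cc(B2OC(C)(C)C(C)(C)O2)cc(OC)c1I | intermediate
4 | methyl 5-hydroxy-2-iodo-3-methoxybenzoate | COC(=O)c1cc(O)cc(OC)c1I | intermediate
5 | methyl 2-iodo-3-methoxy-5-(methoxymethoxy)benzoate | COC(=O)c1cc(OCOC)cc(OC)c1I | intermediate
6 | 2-iodo-3-methoxy-5-(methoxymethoxy)benzoic acid | OC(=O)c1cc(OCOC)cc(OC)c1I | intermediate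
7 | orcinol (5-methylbenzene-1,3-diol) | Cc1cc(O)cc(O)c1 | starting material
8 | 1,3-bis(methoxymethoxy)-5-methylbenzene | COCOc1cc(C)cc(OCOC)c1 | intermediate
9 | [2,6-bis(methoxymethoxy)-4-methylphenyl]lithium | [Li]c1c(OCOC)cc(C)cc1OCOC | intermediate
10 | 2,6-bis(methoxymethoxy)-4-methylbenzaldehyde | O=Cc1c(OCOC)cc(C)cc1OCOC | intermediate
11 | 2,6-dihydroxy-4-methylbenzaldehyde (atranol) | O=Cc1c(O)cc(C)cc1O | intermediate
12 | 3-chloro-2,6-dihydroxy-4-methylbenzaldehyde (chloroatranol) | O=Cc1c(O)cc(C)c(Cl)c1O | intermediate
13 | 3-chloro-2-hydroxy-4-methyl-6-{[tri(propan-2-yl)silyl]oxy}benzaldehyde | O=Cc1c(O)c(Cl)c(C)cc1O[Si](C(C)C)(C(C)C)C(C)C | intermediate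
14 | 2-iodo-3-methoxy-5-(methoxymethoxy)benzoyl chloride | O=C(Cl)c1cc(OCOC)cc(OC)c1I | intermediate
15 | 6-chloro-2-formyl-5-methyl-3-{[tri(propan-2-yl)silyl]oxy}phenyl 2-iodo-3-methoxy-5-(methoxymethoxy)benzoate | O=Cc1c(O[Si](C(C)C)(C(C)C)C(C)C)cc(C)c(Cl)c1OC(=O)c1cc(OCOC)cc(OC)c1I | intermediate
16 | 6-chloro-2-formyl-3-hydroxy-5-methylphenyl 2-iodo-3-methoxy-5-(methoxymethoxy)benzoate | O=Cc1c(O)cc(C)c(Cl)c1OC(=O)c1cc(OCOC)cc(OC)c1I | intermediate
17 | 4-chloro-1-hydroxy-10-methoxy-8-(methoxymethoxy)-3-methyldibenzo[b,e]oxepine-6,11-dione | O=C1Oc2c(Cl)c(C)cc(O)c2C(=O)c2c(OC)cc(OCOC)cc12 | intermediate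
18 | methyl 2-(3-chloro-2,6-dihydroxy-4-methylbenzoyl)-3-methoxy-5-(methoxymethoxy)benzoate | COC(=O)c1cc(OCOC)cc(OC)c1C(=O)c1c(O)cc(C)c(Cl)c1O | intermediate
19 | monochlorosulochrin, methyl 2-(3-chloro-2,6-dihydroxy-4-methylbenzoyl)-5-hydroxy-3-methoxybenzoate | COC(=O)c1cc(O)cc(OC)c1C(=O)c1c(O)cc(C)c(Cl)c1O | target

**Step count and risks**

Total steps: 12. Longest linear sequence: 8 steps (steps 5–12 from orcinol; the ring A branch, steps 1–4 and 9–12, is equally long).

Steps most likely to fail:

1. Step 11 (the proposed new method).
   - What may go wrong: the tethered arylpalladium may fail to reach the formyl C–H through the s-cis ester geometry and lose iodine by protonation instead. The phenoxide of one molecule may attack the activated aryl ester of another (acyl transfer, oligomers), or carbonate may cleave the ester before coupling. The acylpalladium may also lose carbon monoxide.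
   - Fallback (known chemistry, without the tether): it sets out from 8 and 5. NCS chlorination of 8 should give 2-chloro-1,5-bis(methoxymethoxy)-3-methylbenzene F1. Lithiation with n-BuLi between the two acetal oxygens should give [3-chloro-2,6-bis(methoxymethoxy)-4-methylphenyl]lithium F2, which is trapped with B(OMe)3 and hydrolysed to [3-chloro-2,6-bis(methoxymethoxy)-4-methylphenyl]boronic acid F3. A carbonylative Suzuki–Miyaura coupling of F3 with iodide 5 under CO (1 atm), with PdCl2(NHC)(3-chloropyridine) (NHC = 1,3-bis(2,6-diisopropylphenyl)imidazol-2-ylidene), Cs2CO3, chlorobenzene, 80 °C, is a known reaction type for doubly ortho-substituted aryl iodides. It should give methyl 2-[3-chloro-2,6-bis(methoxymethoxy)-4-methylbenzoyl]-3-methoxy-5-(methoxymethoxy)benzoate F4. HCl in methanol then removes the three acetal ethers, and the route is rejoined at the target 19.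

2. Step 8.
   - What may go wrong: loss of regiocontrol, with silylation at the chlorine-flanked oxygen or at both oxygens.
   - Fallback: it sets out from the symmetric diol 11, where mono-silylation with TIPSCl and imidazole poses no regiochemical question and should give 2-hydroxy-4-methyl-6-{[tri(propan-2-yl)silyl]oxy}benzaldehyde F5. Chlorination with NCS follows. Both open positions of F5 are ortho to one oxygen and para to the other, so the choice falls to sterics: the bulky silyl ether shields its neighbouring position, and chlorine should enter next to the free phenol. This returns to the route at 13.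

3. Step 10.
   - What may go wrong: fluoride or the freed phenoxide may attack the activated aryl ester, causing ester cleavage or acyl transfer during desilylation.
   - Fallback: it sets out from 12 and 6 (through 14) and uses no silyl group. DMAP-catalysed acylation of the diol 12 with one equivalent of 14 should take the less hindered, hydrogen-flanked phenol. It should give the regioisomeric ester 4-chloro-2-formyl-3-hydroxy-5-methylphenyl 2-iodo-3-methoxy-5-(methoxymethoxy)benzoate F6, which needs no deprotection. Under the conditions of step 11, F6 should close to the isomeric lactone 2-chloro-1-hydroxy-10-methoxy-8-(methoxymethoxy)-3-methyldibenzo[b,e]oxepine-6,11-dione F7. Methoxide opening of F7 gives the same benzophenone 18, where the route is rejoined.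
   - Price of this fallback: F6 carries an aromatic C–H ortho to the ester oxygen, so six-ring direct arylation may compete with the formyl coupling. For that reason it is the fallback and not the main line.

**Further compounds**

F1 | step 11 | 2-chloro-1,5-bis(methoxymethoxy)-3-methylbenzene | COCOc1cc(C)c(Cl)c(OCOC)c1
F2 | step 11 | [3-chloro-2,6-bis(methoxymethoxy)-4-methylphenyl]lithium | [Li]c1c(OCOC)cc(C)c(Cl)c1OCOC
F3 | step 11 | [3-chloro-2,6-bis(methoxymethoxy)-4-methylphenyl]boronic acid | OB(O)c1c(OCOC)cc(C)c(Cl)c1OCOC
F4 | step 11 | methyl 2-[3-chloro-2,6-bis(methoxymethoxy)-4-methylbenzoyl]-3-methoxy-5-(methoxymethoxy)benzoate | COC(=O)c1cc(OCOC)cc(OC)c1C(=O)c1c(OCOC)cc(C)c(Cl)c1OCOC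
F5 | step 8 | 2-hydroxy-4-methyl-6-{[tri(propan-2-yl)silyl]oxy}benzaldehyde | O=Cc1c(O)cc(C)cc1O[Si](C(C)C)(C(C)C)C(C)C
F6 | step 10 | 4-chloro-2-formyl-3-hydroxy-5-methylphenyl 2-iodo-3-methoxy-5-(methoxymethoxy)benzoate | O=Cc1c(O)c(Cl)c(C)cc1OC(=O)c1cc(OCOC)cc(OC)c1I
F7 | step 10 | 2-chloro-1-hydroxy-10-methoxy-8-(methoxymethoxy)-3-methyldibenzo[b,e]oxepine-6,11-dione | O=C1Oc2cc(C)c(Cl)c(O)c2C(=O)c2c(OC)cc(OCOC)cc12
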